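**Retrosynthetic overview**

1. Labels: guaiacylpropyl arm C7–C8–C9, central arm C7′–C8′–C9′, dihydrobenzofuran O1, C2, C3, C3a, C4–C7, C7a (benzo ring A, dihydrofuran ring B). The strategy rests on C8′: a CH bonded to C8 and to the methylene C7′, which is bonded to the aromatic carbon C5 of ring A. C8′–C7′ is therefore read as a former vinyl group whose inner carbon took C8 from boron and whose terminal carbon took the C5 aryl from palladium.
2. C9′ is cut first (hydroxymethyl from a C8′ pinacol boronate by one-carbon homologation and oxidation). C8–C8′ and C7′–C5 are then cut together by a three-component conjunctive cross-coupling into a C8 secondary boronate, vinylmagnesium bromide and a 5-bromodihydrobenzofuran.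
3. The C8 boronate comes from ferulic acid by copper-catalysed enantioselective protoboration of the O-benzyl, O-silyl coniferyl alcohol.
4. The bromide comes from 5-bromo-2-hydroxy-3-methoxybenzaldehyde. Ring B is the only ring made in the route; it is closed at C2–C3 by dirhodium-carbenoid insertion into the benzylic O–CH2 group before the fragments are joined. The three benzene rings are bought, and no ring forms in or after the key step.
5. Phenols travel as benzyl ethers and primary alcohols as silyl ethers, removed at the end by fluoride and then hydrogenolysis.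

Key step: step 13

Remark (assumption): for the chiral catalysts of steps 4, 10 and 13 the sense of induction is taken to follow the ligand enantiomer, so the enantiomer giving the drawn configuration is used and is to be confirmed on the first batch; the C9 oxygen is carried as a triisopropylsilyl ether because the coupling has to run warm (about 40 °C), so cold cannot be relied on to hold back loss of silanolate from the boron ate complex.

**Route**

Step 1
Reactants: 1 ferulic acid
Product: 2 benzyl (E)-3-(4-benzyloxy-3-methoxyphenyl)prop-2-enoate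
Conditions: BnBr (2.3 equiv), K2CO3 (3 equiv), DMF, 60 °C
Reagents that add atoms: benzyl bromide, BrCc1ccccc1
Why: Double O-alkylation (Williamson etherification and carboxylate alkylation) should proceed cleanly because K2CO3 deprotonates both the phenol and the acid and benzyl bromide is an unhindered SN2 electrophile.

Step 2
Reactants: 2 benzyl (E)-3-(4-benzyloxy-3-methoxyphenyl)prop-2-enoate
Product: 3 (E)-3-(4-benzyloxy-3-methoxyphenyl)prop-2-en-1-ol
Conditions: i-Bu2AlH (3 equiv), CH2Cl2, −78 → 0 °C; aq. potassium sodium tartrate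
Reagents that add atoms: none
Why: 1,2-Reduction of an α,β-unsaturated ester by i-Bu2AlH should give the allylic alcohol and leave the E alkene and the aryl benzyl ether untouched.

Step 3
Reactants: 3 (E)-3-(4-benzyloxy-3-methoxyphenyl)prop-2-en-1-ol
Product: 4 (E)-[3-(4-benzyloxy-3-methoxyphenyl)prop-2-enyloxy]triisopropylsilane
Conditions: TIPSCl (1.2 equiv), imidazole (2.5 equiv), DMF, rt
Reagents that add atoms: triisopropylsilyl chloride, CC(C)[Si](Cl)(C(C)C)C(C)C
Why: Imidazole-promoted silylation of a primary alcohol is routine, and the bulky, weakly Lewis-basic triisopropylsilyl ether is chosen as a poor leaving group for the later boron ate complex.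

Step 4
Reactants: 4 (E)-[3-(4-benzyloxy-3-methoxyphenyl)prop-2-enyloxy]triisopropylsilane; 5 bis(pinacolato)diboron
Product: 6 2-[(2S)-1-(4-benzyloxy-3-methoxyphenyl)-3-(triisopropylsilyloxy)propan-2-yl]-4,4,5,5-tetramethyl-1,3,2-dioxaborolane (C8 boronate)
Conditions: CuCl (5 mol %), chiral sulfonate-bearing imidazolinium salt as NHC precursor (5.5 mol %, enantiomer giving S), NaOtBu (20 mol %), B2pin2 (1.1 equiv), MeOH (2 equiv), THF, −50 → −15 °C
Reagents that add atoms: none
Why: Copper-catalysed enantioselective protoboration of a β-substituted styrene: the ligated copper boryl should add syn across the alkene with copper at the benzylic C7 and boron at C8, the chiral NHC choosing the alkene face and so setting C8, and methanol then protonates the C7–Cu bond; the silyl ether is no leaving group and sits γ to copper, so allylic substitution should not compete.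

Step 5
Reactants: 7 5-bromo-2-hydroxy-3-methoxybenzaldehyde; 8 (4-benzyloxy-3-methoxyphenyl)methanol
Product: 9 2-[(4-benzyloxy-3-methoxyphenyl)methoxy]-5-bromo-3-methoxybenzaldehyde
Conditions: PPh3 (1.3 equiv), DIAD (1.3 equiv), THF, 0 °C → rt
Reagents that add atoms: none
Why: Mitsunobu etherification should work because the phenol is made acidic by the ortho formyl group and the phosphonium-activated primary benzylic alcohol is displaced readily by SN2.

Step 6
Reactants: 9 2-[(4-benzyloxy-3-methoxyphenyl)methoxy]-5-bromo-3-methoxybenzaldehyde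
Product: 10 2-{2-[(4-benzyloxy-3-methoxyphenyl)methoxy]-5-bromo-3-methoxyphenyl}acetonitrile
Conditions: TosMIC (1.3 equiv), t-BuOK (2.5 equiv), DME, −40 °C; then MeOH, reflux
Reagents that add atoms: tosylmethyl isocyanide, [C-]#[N+]CS(=O)(=O)c1ccc(C)cc1
Why: Van Leusen reductive cyanation turns the aldehyde carbon into the benzylic CH2 and adds the nitrile carbon under basic, acid-free conditions that the acid-labile electron-rich benzyl aryl ether should tolerate.

Step 7
Reactants: 10 2-{2-[(4-benzyloxy-3-methoxyphenyl)methoxy]-5-bromo-3-methoxyphenyl}acetonitrile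
Product: 11 2-{2-[(4-benzyloxy-3-methoxyphenyl)methoxy]-5-bromo-3-methoxyphenyl}acetic acid
Conditions: KOH (10 equiv), EtOH/H2O 3:1, reflux; then 1 M HCl to pH 3, 0 °C
Reagents that add atoms: potassium hydroxide, [K+].[OH-]; water, O
Why: Alkaline nitrile hydrolysis should give the arylacetic acid while the aryl ethers and the aryl bromide are inert to hydroxide, and the brief cold acidification spares the benzylic ether.

Step 8
Reactants: 11 2-{2-[(4-benzyloxy-3-methoxyphenyl)methoxy]-5-bromo-3-methoxyphenyl}acetic acid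
Product: 12 methyl 2-{2-[(4-benzyloxy-3-methoxyphenyl)methoxy]-5-bromo-3-methoxyphenyl}acetate
Conditions: MeI (1.5 equiv), K2CO3 (2 equiv), DMF, rt
Reagents that add atoms: iodomethane, CI
Why: Carboxylate O-alkylation with iodomethane is a mild esterification that avoids acid.

Step 9
Reactants: 12 methyl 2-{2-[(4-benzyloxy-3-methoxyphenyl)methoxy]-5-bromo-3-methoxyphenyl}acetate
Product: 13 methyl 2-{2-[(4-benzyloxy-3-methoxyphenyl)methoxy]-5-bromo-3-methoxyphenyl}-2-diazoacetate
Conditions: p-ABSA (1.3 equiv), DBU (1.5 equiv), MeCN, 0 °C → rt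
Reagents that add atoms: 4-acetamidobenzenesulfonyl azide, CC(=O)Nc1ccc(cc1)S(=O)(=O)N=[N+]=[N-]
Why: Regitz diazo transfer to the DBU-generated arylacetate enolate is the standard entry to aryldiazoacetates and should tolerate the ortho alkoxy group.

Step 10
Reactants: 13 methyl 2-{2-[(4-benzyloxy-3-methoxyphenyl)methoxy]-5-bromo-3-methoxyphenyl}-2-diazoacetate
Product: 15 methyl (2S,3S)-2-(4-benzyloxy-3-methoxyphenyl)-5-bromo-7-methoxy-2,3-dihydro-1-benzofuran-3-carboxylate (2,3-trans), via cis ester 14 (not isolated)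
Conditions: Rh2(R-PTTL)4 (dirhodium tetrakis[N-phthaloyl-(R)-tert-leucinate], 1 mol %; or its enantiomer, whichever gives 2S), toluene, −60 °C; then solvent swap, NaOMe (0.3 equiv), MeOH/THF, rt
Reagents that add atoms: none
Why: Intramolecular dirhodium-carbenoid C–H insertion into the doubly activated benzylic O–CH2 group should close ring B (five-membered, C2–C3 bond) and set C2 under catalyst control, giving the cis ester first, after which methoxide epimerises C3 through the ester enolate to the more stable trans isomer.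

Step 11
Reactants: 15 methyl (2S,3S)-2-(4-benzyloxy-3-methoxyphenyl)-5-bromo-7-methoxy-2,3-dihydro-1-benzofuran-3-carboxylate
Product: 16 [(2S,3R)-2-(4-benzyloxy-3-methoxyphenyl)-5-bromo-7-methoxy-2,3-dihydro-1-benzofuran-3-yl]methanol (2,3-trans)
Conditions: LiBH4 (2 equiv), MeOH (2 equiv), THF, 0 °C → rt
Reagents that add atoms: none
Why: Borohydride reduction of the methyl ester should give the primary alcohol without touching the aryl bromide or the stereocentres (the descriptor at C3 changes only because the substituent priorities change).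

Step 12
Reactants: 16 [(2S,3R)-2-(4-benzyloxy-3-methoxyphenyl)-5-bromo-7-methoxy-2,3-dihydro-1-benzofuran-3-yl]methanol
Product: 17 {[(2S,3R)-2-(4-benzyloxy-3-methoxyphenyl)-5-bromo-7-methoxy-2,3-dihydro-1-benzofuran-3-yl]methoxy}(tert-butyl)dimethylsilane (2,3-trans)
Conditions: TBSCl (1.3 equiv), imidazole (2.5 equiv), DMF, rt
Reagents that add atoms: tert-butyldimethylsilyl chloride, CC(C)(C)[Si](C)(C)Cl
Why: Routine silylation masks the only protic group so that the bromide can meet the boron ate complex.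

Step 13
Reactants: 6 C8 boronate; 18 vinylmagnesium bromide; 17 trans-5-bromodihydrobenzofuran silyl ether
Product: 20 2-[(2R,3R)-1-[(2S,3R)-2-(4-benzyloxy-3-methoxyphenyl)-3-(tert-butyldimethylsilyloxymethyl)-7-methoxy-2,3-dihydro-1-benzofuran-5-yl]-3-[(4-benzyloxy-3-methoxyphenyl)methyl]-4-(triisopropylsilyloxy)butan-2-yl]-4,4,5,5-tetramethyl-1,3,2-dioxaborolane (C8′ boronate), via vinylboron ate complex 19 (not isolated)
Conditions: 6 (1.3 equiv), NaOTf (3 equiv), THF, 0 °C; vinylMgBr (1.3 equiv), 0 °C → rt, 30 min; then 17 (1.0 equiv), Pd(OAc)2 (3 mol %), MandyPhos (3.6 mol %, enantiomer giving R at C8′), THF, 40 °C, 24 h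
Reagents that add atoms: none
Why: Vinylmagnesium bromide adds to the boron of 6 to give the four-coordinate complex 19, while bromide 17 adds oxidatively to zerovalent palladium and, after triflate-assisted loss of bromide, the cationic arylpalladium species (divalent palladium) binds the vinyl π bond of 19. This coordination triggers an anti-periplanar 1,2-metallate shift in which C8 moves from boron to the inner vinyl carbon (C8′) with retention while palladium bonds to the terminal carbon (C7′), and reductive elimination then joins C7′ to C5 of ring A and returns zerovalent palladium. The closest known reaction is the Pd/MandyPhos enantioselective conjunctive cross-coupling of Grignard-derived vinylboron ate complexes with aryl halides or triflates in the presence of a triflate salt; a secondary, β-oxygenated migrating group lies at the edge of that scope. No ring is closed. The new centre C8′ is set by the chiral bisphosphine, which selects the face of the bound vinyl group (the ligand enantiomer matched to the S centre of 6 is used), and C8 keeps its configuration because the shift is stereoretentive. The step needs the metallate shift to outrun direct vinyl transfer to palladium and loss of silanolate from C9; the hindered pinacolato ligand on boron, the bulky non-coordinating triisopropylsilyl ether and the moderate 40 °C are meant to secure this.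

Step 14
Reactants: 20 C8′ boronate
Product: 22 (2R,3R)-2-{[(2S,3R)-2-(4-benzyloxy-3-methoxyphenyl)-3-(tert-butyldimethylsilyloxymethyl)-7-methoxy-2,3-dihydro-1-benzofuran-5-yl]methyl}-3-[(4-benzyloxy-3-methoxyphenyl)methyl]-4-(triisopropylsilyloxy)butan-1-ol, via homologated primary boronate 21 (not isolated)
Conditions: ICH2Cl (3 equiv), n-BuLi (2.5 equiv), THF, −78 °C → rt; then 2 M NaOH, 30% H2O2, 0 °C → rt
Reagents that add atoms: chloroiodomethane, ClCI; hydrogen peroxide, OO
Why: Matteson homologation (chloromethyllithium made in situ by fast iodine–lithium exchange adds to boron, and C8′ migrates to the CH2 with retention as chloride leaves) followed by stereoretentive peroxide oxidation of the new primary C–B bond should install C9′ as CH2OH without touching C8′ or C8.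

Step 15
Reactants: 22 monoalcohol bis-silyl ether
Product: 23 (2R,3R)-2-{[(2S,3R)-2-(4-benzyloxy-3-methoxyphenyl)-3-(hydroxymethyl)-7-methoxy-2,3-dihydro-1-benzofuran-5-yl]methyl}-3-[(4-benzyloxy-3-methoxyphenyl)methyl]butane-1,4-diol
Conditions: Bu4NF (3 equiv), THF, 0 °C → rt
Reagents that add atoms: none
Why: Fluoride-driven desilylation should remove both primary silyl ethers (TBS and TIPS) without affecting benzyl ethers or stereocentres.

Step 16
Reactants: 23 triol bis-benzyl ether
Product: 24 (2R,3R)-2-{[(2S,3R)-2-(4-hydroxy-3-methoxyphenyl)-3-(hydroxymethyl)-7-methoxy-2,3-dihydro-1-benzofuran-5-yl]methyl}-3-[(4-hydroxy-3-methoxyphenyl)methyl]butane-1,4-diol (CNP0256425.1)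
Conditions: H2 (1 atm), Pd/C (10 wt % palladium on carbon), EtOAc/MeOH, rt, stopped once both benzyl groups are gone
Reagents that add atoms: none
Why: Catalytic hydrogenolysis of aryl benzyl ethers is fast under neutral conditions at 1 atm, so both phenols should be freed before the benzylic C2–O1 bond of ring B is attacked.

**Compound list**

1 | ferulic acid, (E)-3-(4-hydroxy-3-methoxyphenyl)prop-2-enoic acid | COc1cc(/C=C/C(=O)O)ccc1O | starting material
2 | benzyl (E)-3-(4-benzyloxy-3-methoxyphenyl)prop-2-enoate | COc1cc(/C=C/C(=O)OCc2ccccc2)ccc1OCc1ccccc1 | intermediate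
3 | (E)-3-(4-benzyloxy-3-methoxyphenyl)prop-2-en-1-ol | COc1cc(/C=C/CO)ccc1OCc1ccccc1 | intermediate
4 | (E)-[3-(4-benzyloxy-3-methoxyphenyl)prop-2-enyloxy]triisopropylsilane | COc1cc(/C=C/CO[Si](C(C)C)(C(C)C)C(C)C)ccc1OCc1ccccc1 | intermediate
5 | bis(pinacolato)diboron | CC1(C)OB(OC1(C)C)B1OC(C)(C)C(C)(C)O1 | starting material
6 | 2-[(2S)-1-(4-benzyloxy-3-methoxyphenyl)-3-(triisopropylsilyloxy)propan-2-yl]-4,4,5,5-tetramethyl-1,3,2-dioxaborolane | COc1cc(C[C@@H](CO[Si](C(C)C)(C(C)C)C(C)C)B2OC(C)(C)C(C)(C)O2)ccc1OCc1ccccc1 | intermediate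
7 | 5-bromo-2-hydroxy-3-methoxybenzaldehyde | COc1cc(Br)cc(C=O)c1O | starting material
8 | (4-benzyloxy-3-methoxyphenyl)methanol | COc1cc(CO)ccc1OCc1ccccc1 | starting material
9 | 2-[(4-benzyloxy-3-methoxyphenyl)methoxy]-5-bromo-3-methoxybenzaldehyde | COc1cc(Br)cc(C=O)c1OCc1ccc(OCc2ccccc2)c(OC)c1 | intermediate
10 | 2-{2-[(4-benzyloxy-3-methoxyphenyl)methoxy]-5-bromo-3-methoxyphenyl}acetonitrile | COc1cc(Br)cc(CC#N)c1OCc1ccc(OCc2ccccc2)c(OC)c1 | intermediate
11 | 2-{2-[(4-benzyloxy-3-methoxyphenyl)methoxy]-5-bromo-3-methoxyphenyl}acetic acid | COc1cc(Br)cc(CC(=O)O)c1OCc1ccc(OCc2ccccc2)c(OC)c1 | intermediate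
12 | methyl 2-{2-[(4-benzyloxy-3-methoxyphenyl)methoxy]-5-bromo-3-methoxyphenyl}acetate | COc1cc(Br)cc(CC(=O)OC)c1OCc1ccc(OCc2ccccc2)c(OC)c1 | intermediate
13 | methyl 2-{2-[(4-benzyloxy-3-methoxyphenyl)methoxy]-5-bromo-3-methoxyphenyl}-2-diazoacetate | COc1cc(Br)cc(C(=[N+]=[N-])C(=O)OC)c1OCc1ccc(OCc2ccccc2)c(OC)c1 | intermediate
14 | methyl (2S,3R)-2-(4-benzyloxy-3-methoxyphenyl)-5-bromo-7-methoxy-2,3-dihydro-1-benzofuran-3-carboxylate (2,3-cis) | Brc1cc(OC)c2c(c1)[C@@H](C(=O)OC)[C@@H](c1ccc(OCc3ccccc3)c(OC)c1)O2 | intermediate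
15 | methyl (2S,3S)-2-(4-benzyloxy-3-methoxyphenyl)-5-bromo-7-methoxy-2,3-dihydro-1-benzofuran-3-carboxylate (2,3-trans) | Brc1cc(OC)c2c(c1)[C@H](C(=O)OC)[C@@H](c1ccc(OCc3ccccc3)c(OC)c1)O2 | intermediate
16 | [(2S,3R)-2-(4-benzyloxy-3-methoxyphenyl)-5-bromo-7-methoxy-2,3-dihydro-1-benzofuran-3-yl]methanol (2,3-trans) | Brc1cc(OC)c2c(c1)[C@H](CO)[C@@H](c1ccc(OCc3ccccc3)c(OC)c1)O2 | intermediate
17 | {[(2S,3R)-2-(4-benzyloxy-3-methoxyphenyl)-5-bromo-7-methoxy-2,3-dihydro-1-benzofuran-3-yl]methoxy}(tert-butyl)dimethylsilane (2,3-trans) | Brc1cc(OC)c2c(c1)[C@H](CO[Si](C)(C)C(C)(C)C)[C@@H](c1ccc(OCc3ccccc3)c(OC)c1)O2 | intermediate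
18 | vinylmagnesium bromide | C=C[Mg]Br | starting material
19 | bromomagnesium [(2S)-1-(4-benzyloxy-3-methoxyphenyl)-3-(triisopropylsilyloxy)propan-2-yl](ethenyl)(pinacolato)borate | COc1cc(C[C@@H](CO[Si](C(C)C)(C(C)C)C(C)C)[B-]2(C=C)OC(C)(C)C(C)(C)O2)ccc1OCc1ccccc1.[Mg+]Br | intermediate
20 | 2-[(2R,3R)-1-[(2S,3R)-2-(4-benzyloxy-3-methoxyphenyl)-3-(tert-butyldimethylsilyloxymethyl)-7-methoxy-2,3-dihydro-1-benzofuran-5-yl]-3-[(4-benzyloxy-3-methoxyphenyl)methyl]-4-(triisopropylsilyloxy)butan-2-yl]-4,4,5,5-tetramethyl-1,3,2-dioxaborolane | COc1cc(C[C@@H](CO[Si](C(C)C)(C(C)C)C(C)C)[C@H](B2OC(C)(C)C(C)(C)O2)Cc2cc(OC)c3c(c2)[C@H](CO[Si](C)(C)C(C)(C)C)[C@@H](c2ccc(OCc4ccccc4)c(OC)c2)O3)ccc1OCc1ccccc1 | intermediate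
21 | 2-[(2R,3R)-2-{[(2S,3R)-2-(4-benzyloxy-3-methoxyphenyl)-3-(tert-butyldimethylsilyloxymethyl)-7-methoxy-2,3-dihydro-1-benzofuran-5-yl]methyl}-3-[(4-benzyloxy-3-methoxyphenyl)methyl]-4-(triisopropylsilyloxy)butyl]-4,4,5,5-tetramethyl-1,3,2-dioxaborolane | COc1cc(C[C@@H](CO[Si](C(C)C)(C(C)C)C(C)C)[C@H](CB2OC(C)(C)C(C)(C)O2)Cc2cc(OC)c3c(c2)[C@H](CO[Si](C)(C)C(C)(C)C)[C@@H](c2ccc(OCc4ccccc4)c(OC)c2)O3)ccc1OCc1ccccc1 | intermediate
22 | (2R,3R)-2-{[(2S,3R)-2-(4-benzyloxy-3-methoxyphenyl)-3-(tert-butyldimethylsilyloxymethyl)-7-methoxy-2,3-dihydro-1-benzofuran-5-yl]methyl}-3-[(4-benzyloxy-3-methoxyphenyl)methyl]-4-(triisopropylsilyloxy)butan-1-ol | COc1cc(C[C@@H](CO[Si](C(C)C)(C(C)C)C(C)C)[C@H](CO)Cc2cc(OC)c3c(c2)[C@H](CO[Si](C)(C)C(C)(C)C)[C@@H](c2ccc(OCc4ccccc4)c(OC)c2)O3)ccc1OCc1ccccc1 | intermediate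
23 | (2R,3R)-2-{[(2S,3R)-2-(4-benzyloxy-3-methoxyphenyl)-3-(hydroxymethyl)-7-methoxy-2,3-dihydro-1-benzofuran-5-yl]methyl}-3-[(4-benzyloxy-3-methoxyphenyl)methyl]butane-1,4-diol | COc1cc(C[C@@H](CO)[C@H](CO)Cc2cc(OC)c3c(c2)[C@H](CO)[C@@H](c2ccc(OCc4ccccc4)c(OC)c2)O3)ccc1OCc1ccccc1 | intermediate
24 | (2R,3R)-2-{[(2S,3R)-2-(4-hydroxy-3-methoxyphenyl)-3-(hydroxymethyl)-7-methoxy-2,3-dihydro-1-benzofuran-5-yl]methyl}-3-[(4-hydroxy-3-methoxyphenyl)methyl]butane-1,4-diol | COc1cc(C[C@@H](CO)[C@H](CO)Cc2cc(OC)c3c(c2)[C@H](CO)[C@@H](c2ccc(O)c(OC)c2)O3)ccc1O | target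

**Step count and risks**

Total step count: 16.
Longest linear sequence: 12 steps (steps 5–12, then 13–16); the boronate arm (steps 1–4) converges at step 13.

Steps most likely to fail:

1. Step 13. The ate complex may lose silanolate from C9 (β-elimination to an allylarene) before the palladium-induced shift. The vinyl group may be transferred directly to palladium instead of C8 migrating. Facial control at C8′ may be eroded if the resident C8 centre opposes the ligand. Fallback (reagent-controlled lithiation–borylation, a known 1,2-metallate homologation run cold): it sets out from bromide 17 and uses boronate 6. Suzuki–Miyaura vinylation of 17 with potassium vinyltrifluoroborate (PdCl2(dppf), Cs2CO3, THF/H2O, 80 °C) should give the 5-ethenyl dihydrobenzofuran F1. Hydroboration–oxidation (9-BBN, THF; then NaOH, H2O2) should give the 2-arylethanol F2. Mitsunobu esterification with 2,4,6-triisopropylbenzoic acid (PPh3, DIAD) should give the triisopropylbenzoate F3. Deprotonation of F3 α to oxygen with s-BuLi and sparteine (the enantiomer, or its surrogate, that leads to R at C8′) in Et2O at −78 °C, addition of 6, and warming (MgBr2·OEt2 in MeOH if needed) should effect borylation with retention and migration of C8 with loss of the benzoate. This gives 20, where the route is rejoined.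

2. Step 4. Regiochemical leakage (boron at C7, copper at C8, then loss of silanolate as an allylic substitution) or insufficient facial selectivity on the electron-rich styrene would compromise the C8 centre. Fallback (diboration, then site-selective cross-coupling): it sets out from bis(pinacolato)diboron 5. Enantioselective diboration of commercial allyloxytriisopropylsilane (Pt(dba)3, TADDOL-derived phosphonite, THF, 60 °C) should give the (S)-1,2-bis(pinacolboryl)-3-(triisopropylsilyloxy)propane F4. Suzuki–Miyaura coupling with commercial 1-(benzyloxy)-4-bromo-2-methoxybenzene (Pd(OAc)2, RuPhos, KOH, THF/H2O, 70 °C) should engage only the primary C–B bond, which is activated by the neighbouring boronate. This gives 6 directly.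

3. Step 14. Chloromethyllithium may decompose faster than it adds to the congested C8′ boron, leaving 20 unconverted, so that oxidation would give the secondary alcohol instead of the homologated one. Fallback (vinylation and oxidative cleavage with a stable nucleophile): it sets out from 20. Zweifel olefination (vinylmagnesium bromide 18 in THF/DMSO, −78 °C; I2; NaOMe) should give the C8′-ethenyl compound F5 with retention. Lemieux–Johnson cleavage (K2OsO4·2H2O cat., NaIO4, 2,6-lutidine, dioxane/H2O) should give the aldehyde F6, which is reduced at once with NaBH4 to avoid epimerisation at C8′. This gives 22, where the route is rejoined.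

Further compounds
F1 | step 13 | tert-butyl{[(2S,3R)-2-(4-benzyloxy-3-methoxyphenyl)-5-ethenyl-7-methoxy-2,3-dihydro-1-benzofuran-3-yl]methoxy}dimethylsilane | C=Cc1cc(OC)c2c(c1)[C@H](CO[Si](C)(C)C(C)(C)C)[C@@H](c1ccc(OCc3ccccc3)c(OC)c1)O2
F2 | step 13 | 2-[(2S,3R)-2-(4-benzyloxy-3-methoxyphenyl)-3-(tert-butyldimethylsilyloxymethyl)-7-methoxy-2,3-dihydro-1-benzofuran-5-yl]ethan-1-ol | OCCc1cc(OC)c2c(c1)[C@H](CO[Si](C)(C)C(C)(C)C)[C@@H](c1ccc(OCc3ccccc3)c(OC)c1)O2
F3 | step 13 | 2-[(2S,3R)-2-(4-benzyloxy-3-methoxyphenyl)-3-(tert-butyldimethylsilyloxymethyl)-7-methoxy-2,3-dihydro-1-benzofuran-5-yl]ethyl 2,4,6-triisopropylbenzoate | CC(C)c1cc(C(C)C)c(C(=O)OCCc2cc(OC)c3c(c2)[C@H](CO[Si](C)(C)C(C)(C)C)[C@@H](c2ccc(OCc4ccccc4)c(OC)c2)O3)c(C(C)C)c1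
F4 | step 4 | (S)-1,2-bis(4,4,5,5-tetramethyl-1,3,2-dioxaborolan-2-yl)-3-(triisopropylsilyloxy)propane | CC1(C)OB(C[C@@H](CO[Si](C(C)C)(C(C)C)C(C)C)B2OC(C)(C)C(C)(C)O2)OC1(C)C
F5 | step 14 | C8′-ethenyl analogue of 20 (CH=CH2 in place of the boronate, same spatial arrangement; 8R,8′S) | COc1cc(C[C@@H](CO[Si](C(C)C)(C(C)C)C(C)C)[C@H](C=C)Cc2cc(OC)c3c(c2)[C@H](CO[Si](C)(C)C(C)(C)C)[C@@H](c2ccc(OCc4ccccc4)c(OC)c2)O3)ccc1OCc1ccccc1
F6 | step 14 | (2R,3R)-2-{[(2S,3R)-2-(4-benzyloxy-3-methoxyphenyl)-3-(tert-butyldimethylsilyloxymethyl)-7-methoxy-2,3-dihydro-1-benzofuran-5-yl]methyl}-3-[(4-benzyloxy-3-methoxyphenyl)methyl]-4-(triisopropylsilyloxy)butanal | COc1cc(C[C@@H](CO[Si](C(C)C)(C(C)C)C(C)C)[C@H](C=O)Cc2cc(OC)c3c(c2)[C@H](CO[Si](C)(C)C(C)(C)C)[C@@H](c2ccc(OCc4ccccc4)c(OC)c2)O3)ccc1OCc1ccccc1
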